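C1–C10 are the decalin carbons in drimane numbering (ring A = C1–C5 and C10, ring B = C5–C10); C11–C19 run from C9 along the chain to the arene.
Last bonds made: O12–S (sulfation), then back to C18–C19 and C17–CH3 (methylalumination of a C17≡C18 alkyne and benzylation with the masked hydroquinone).
Ring B is closed last, by forming C9–C10 in a cation–olefin cyclization of a monocyclic precursor: ring A, an (S)-2,6,6-trimethylcyclohex-2-enyl unit with its alkene at C1=C10, already carries the whole C6–C16 chain with both side-chain stereocentres.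
The feature that allows this: ring B is a cyclohexene whose trisubstituted C7=C8 bond (methyl on C8) lies next to the C9 stereocentre and the quaternary C10, with H-5 on the neighbouring fusion carbon. This is the trace left when an E-C8=C9 alkene attacks a tertiary C10 cation and H-7 is lost.
The cyclization substrate is cut at C9–C11 and C8–CH3 into a ring A alkyne and an oxirane from (R)-citronellal (C11–C16, C13 from the chiral pool, C12 by catalyst-controlled chlorination). Ring A and the arene are bought, the oxirane is a temporary ring (made in step 6, opened in step 9), and ring B closes in step 11.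

Key step: step 11

Remark: the target and the sulfate before it are written as free hydrogen sulfates, as in the given structure; on the bench they would be handled as sodium salts.

Step 1
Reactants: 1 2,4,4-trimethylcyclohex-2-en-1-one
Product: 2 (1R)-2,4,4-trimethylcyclohex-2-en-1-ol
Conditions: BH3·SMe2, (S)-2-methyl-CBS-oxazaborolidine (10 mol %), THF, −20 °C
Reagents that add atoms: none
Why: Corey–Bakshi–Shibata reduction, in which the trisubstituted-alkene arm of the enone acts as the large group, so hydride should add to one carbonyl face and give the (R)-allylic alcohol whose C–O bond defines the face used in step 2.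

Step 2
Reactants: 2 (1R)-2,4,4-trimethylcyclohex-2-en-1-ol
Product: 4 N,N-dimethyl-2-[(1S)-2,6,6-trimethylcyclohex-2-en-1-yl]acetamide, via ketene N,O-acetal 3 (not isolated)
Conditions: CH3C(OMe)2NMe2, xylene, 140 °C
Reagents that add atoms: N,N-dimethylacetamide dimethyl acetal CC(OC)(OC)N(C)C
Why: Eschenmoser–Claisen rearrangement, in which the suprafacial [3,3] shift of ketene N,O-acetal 3 makes the new C–C bond at the ring carbon next to the gem-dimethyl group on the face that carried the oxygen, setting the (S) centre (the later C5) and moving the ring alkene to C1=C10.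

Step 3
Reactants: 4 N,N-dimethyl-2-[(1S)-2,6,6-trimethylcyclohex-2-en-1-yl]acetamide
Product: 5 2-[(1S)-2,6,6-trimethylcyclohex-2-en-1-yl]ethan-1-ol
Conditions: LiEt3BH, THF, 0 to 25 °C; then H2O
Reagents that add atoms: none
Why: LiEt3BH reduces a tertiary amide to the primary alcohol with C–N cleavage and touches neither the alkene nor the stereocentre.

Step 4
Reactants: 5 2-[(1S)-2,6,6-trimethylcyclohex-2-en-1-yl]ethan-1-ol
Product: 6 (6S)-6-(2-iodoethyl)-1,5,5-trimethylcyclohex-1-ene
Conditions: I2, PPh3, imidazole, CH2Cl2, 0 °C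
Reagents that add atoms: iodine II
Why: Appel-type iodination of a primary alcohol is neutral and leaves the ring alkene and the adjacent stereocentre alone.

Step 5
Reactants: 6 (6S)-6-(2-iodoethyl)-1,5,5-trimethylcyclohex-1-ene
Product: 7 (6S)-6-(but-3-yn-1-yl)-1,5,5-trimethylcyclohex-1-ene
Conditions: LiC≡CH·H2NCH2CH2NH2, DMSO, 25 °C
Reagents that add atoms: lithium acetylide–ethylenediamine complex [Li+].[C-]#C.NCCN
Why: SN2 alkylation of lithium acetylide by an unhindered primary iodide, which adds the two alkyne carbons C8 and C9.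

Step 6
Reactants: 8 (R)-citronellal, (3R)-3,7-dimethyloct-6-enal
Product: 11 (2S)-2-[(2R)-6-methylhept-5-en-2-yl]oxirane, via alpha-chloro aldehyde 9 (not isolated), via chlorohydrin 10 (not isolated)
Conditions: N-chlorosuccinimide, 2,5-diphenylpyrrolidine (10 mol %, the C2-symmetric enantiomer that delivers the (2R)-chloride), CH2Cl2, 0 °C; then NaBH4, MeOH, 0 °C; then KOH, EtOH/H2O, 25 °C
Reagents that add atoms: none
Why: Enamine-catalysed α-chlorination puts chlorine on C12 under catalyst control (the C13 methyl centre comes from the chiral pool and has little say), NaBH4 reduces the labile chloro aldehyde at once, and Williamson closure with inversion at C12 gives the (S)-oxirane.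

Step 7
Reactants: 11 (2S)-2-[(2R)-6-methylhept-5-en-2-yl]oxirane
Product: 13 (4R)-4-[(2S)-oxiran-2-yl]pentan-1-ol, via epoxy aldehyde 12 (not isolated)
Conditions: O3, CH2Cl2, −78 °C; PPh3, −78 to 0 °C; then NaBH4, MeOH, 0 °C
Reagents that add atoms: ozone [O-][O+]=O
Why: Ozonolysis cleaves the only C=C bond while the oxirane is inert to ozone, and reduction in the same flask gives the primary alcohol that carries C16.

Step 8
Reactants: 13 (4R)-4-[(2S)-oxiran-2-yl]pentan-1-ol
Product: 14 (2S)-2-[(2R)-5-chloropentan-2-yl]oxirane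
Conditions: PPh3, CCl4, CH2Cl2, 0 to 25 °C
Reagents that add atoms: tetrachloromethane ClC(Cl)(Cl)Cl
Why: Appel chlorination under neutral conditions spares the oxirane and gives a primary chloride that is inert to every step up to step 12.

Step 9
Reactants: 7 (6S)-6-(but-3-yn-1-yl)-1,5,5-trimethylcyclohex-1-ene; 14 (2S)-2-[(2R)-5-chloropentan-2-yl]oxirane
Product: 17 (4R,5R,7E)-1-chloro-4,8-dimethyl-10-[(1S)-2,6,6-trimethylcyclohex-2-en-1-yl]dec-7-en-5-ol, via alkenylalane 15 (not isolated), via lithium alkenylalanate 16 (not isolated)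
Conditions: Me3Al, Cp2ZrCl2 (cat.), CH2Cl2, 25 °C; volatiles removed; n-BuLi, hexane/THF, −78 to 0 °C; then 14, 0 to 25 °C
Reagents that add atoms: trimethylaluminium C[Al](C)C
Why: Zirconium-catalysed methylalumination (Negishi carboalumination) adds methyl and aluminium syn across the terminal alkyne with methyl on the internal carbon, and the butyl ate complex of the resulting E-alkenylalane opens the oxirane at its CH2 carbon with retention of alkene geometry and without touching C12.

Step 10
Reactants: 17 (4R,5R,7E)-1-chloro-4,8-dimethyl-10-[(1S)-2,6,6-trimethylcyclohex-2-en-1-yl]dec-7-en-5-ol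
Product: 18 (4R,5R,7E)-1-chloro-4,8-dimethyl-10-[(1S)-2,6,6-trimethylcyclohex-2-en-1-yl]dec-7-en-5-yl 2,2-dimethylpropanoate
Conditions: pivaloyl chloride, DMAP, pyridine, CH2Cl2, 40 °C
Reagents that add atoms: pivaloyl chloride CC(C)(C)C(=O)Cl
Why: DMAP-catalysed acylation gives a pivalate that removes the nucleophilicity of O12 (which would otherwise capture the C8 cation in step 11) and survives superacid, acetylide and Me3Al.

Step 11
Reactants: 18 (4R,5R,7E)-1-chloro-4,8-dimethyl-10-[(1S)-2,6,6-trimethylcyclohex-2-en-1-yl]dec-7-en-5-yl 2,2-dimethylpropanoate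
Product: 21 (2R,3R)-6-chloro-3-methyl-1-[(1S,4aS,8aS)-2,5,5,8a-tetramethyl-1,4,4a,5,6,7,8,8a-octahydronaphthalen-1-yl]hexan-2-yl 2,2-dimethylpropanoate, via tertiary C10 cation 19 (not isolated), via bicyclic C8 cation 20 (not isolated)
Conditions: FSO3H (5 equiv), i-PrNO2, −78 °C; Et3N quench at −78 °C
Reagents that add atoms: none
Why: Protonation of the ring A alkene at C1 gives the tertiary C10 cation 19, the E-C8=C9 alkene attacks it through C9 to give the tertiary C8 cation 20, and loss of the axial H-7 on amine quench leaves the C7=C8 bond. The closest known reaction type is the fluorosulfonic acid cyclization of open-chain and monocyclic farnesyl-type esters to drim-7-enes, together with the acid closure of monocyclic homofarnesyl precursors to the ambroxide skeleton. Ring B closes in the 6-endo-trig mode through a chair-like transition state in which the side chain on C5 is equatorial on ring A. C10 is controlled by the existing C5 stereocentre (C9 bonds on the face that leaves the C10 methyl axial and trans to H-5, giving the trans-decalin), and C9 is controlled by the E geometry of the alkene, which places C11 equatorial. The step needs protonation at the ring alkene and not at C8=C9, which the O-protonated pivalate on C12, two carbons from C9, should secure by deactivating the side-chain alkene; it needs ring closure to outrun a 1,2-hydride shift from C5 to C10, for which the low temperature and the fast six-membered closure are relied on; and it needs proton loss toward C7, for which the precedent is formation of the endocyclic trisubstituted alkene under these conditions.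

Step 12
Reactants: 21 (2R,3R)-6-chloro-3-methyl-1-[(1S,4aS,8aS)-2,5,5,8a-tetramethyl-1,4,4a,5,6,7,8,8a-octahydronaphthalen-1-yl]hexan-2-yl 2,2-dimethylpropanoate
Product: 22 (2R,3R)-3-methyl-1-[(1S,4aS,8aS)-2,5,5,8a-tetramethyl-1,4,4a,5,6,7,8,8a-octahydronaphthalen-1-yl]oct-7-yn-2-yl 2,2-dimethylpropanoate
Conditions: LiC≡CH·H2NCH2CH2NH2, NaI (cat.), DMSO, 25 °C
Reagents that add atoms: lithium acetylide–ethylenediamine complex [Li+].[C-]#C.NCCN
Why: SN2 displacement of the primary chloride by lithium acetylide with iodide catalysis, in which the hindered pivalate resists the basic medium and the trisubstituted alkene is inert.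

Step 13
Reactants: 22 (2R,3R)-3-methyl-1-[(1S,4aS,8aS)-2,5,5,8a-tetramethyl-1,4,4a,5,6,7,8,8a-octahydronaphthalen-1-yl]oct-7-yn-2-yl 2,2-dimethylpropanoate; 23 2-(chloromethyl)-1,4-dimethoxybenzene (2,5-dimethoxybenzyl chloride)
Product: 25 (2R,3R,7E)-9-(2,5-dimethoxyphenyl)-3,7-dimethyl-1-[(1S,4aS,8aS)-2,5,5,8a-tetramethyl-1,4,4a,5,6,7,8,8a-octahydronaphthalen-1-yl]non-7-en-2-yl 2,2-dimethylpropanoate, via alkenylalane 24 (not isolated)
Conditions: Me3Al, Cp2ZrCl2, CH2Cl2, 25 °C; then 23, Pd(PPh3)4 (cat.), THF, 25 °C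
Reagents that add atoms: trimethylaluminium C[Al](C)C
Why: Negishi methylalumination of the terminal alkyne gives the E-alkenylalane with methyl on C17 by syn addition, and palladium-catalysed cross-coupling of this alane with the benzylic chloride forms C18–C19 with retention, so the E-trisubstituted alkene is set by the carbometalation.

Step 14
Reactants: 25 (2R,3R,7E)-9-(2,5-dimethoxyphenyl)-3,7-dimethyl-1-[(1S,4aS,8aS)-2,5,5,8a-tetramethyl-1,4,4a,5,6,7,8,8a-octahydronaphthalen-1-yl]non-7-en-2-yl 2,2-dimethylpropanoate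
Product: 26 (2R,3R,7E)-9-(2,5-dimethoxyphenyl)-3,7-dimethyl-1-[(1S,4aS,8aS)-2,5,5,8a-tetramethyl-1,4,4a,5,6,7,8,8a-octahydronaphthalen-1-yl]non-7-en-2-ol
Conditions: i-Bu2AlH, CH2Cl2, −78 °C
Reagents that add atoms: none
Why: Reductive cleavage of the pivalate with i-Bu2AlH at low temperature frees the C12 hydroxyl and leaves both alkenes and the aryl methyl ethers untouched.

Step 15
Reactants: 26 (2R,3R,7E)-9-(2,5-dimethoxyphenyl)-3,7-dimethyl-1-[(1S,4aS,8aS)-2,5,5,8a-tetramethyl-1,4,4a,5,6,7,8,8a-octahydronaphthalen-1-yl]non-7-en-2-ol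
Product: 27 (2R,3R,7E)-9-(2,5-dimethoxyphenyl)-3,7-dimethyl-1-[(1S,4aS,8aS)-2,5,5,8a-tetramethyl-1,4,4a,5,6,7,8,8a-octahydronaphthalen-1-yl]non-7-en-2-yl hydrogen sulfate
Conditions: SO3·pyridine, pyridine, 25 °C
Reagents that add atoms: sulfur trioxide–pyridine complex O=S(=O)=O.c1ccncc1
Why: O-Sulfation of the only free hydroxyl with the SO3·pyridine complex, with the phenols still masked as methyl ethers so that no aryl sulfate can form.

Step 16
Reactants: 27 (2R,3R,7E)-9-(2,5-dimethoxyphenyl)-3,7-dimethyl-1-[(1S,4aS,8aS)-2,5,5,8a-tetramethyl-1,4,4a,5,6,7,8,8a-octahydronaphthalen-1-yl]non-7-en-2-yl hydrogen sulfate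
Product: 29 target, via quinone sulfate 28 (not isolated)
Conditions: (NH4)2Ce(NO3)6, MeCN/H2O, 0 °C; then Na2S2O4, H2O/EtOAc, 25 °C, argon
Reagents that add atoms: water O
Why: Oxidative demethylation of the hydroquinone dimethyl ether by (NH4)2Ce(NO3)6 gives the quinone (both quinone oxygens come from water) and dithionite reduces it to the hydroquinone, while the sulfate monoester and the two trisubstituted alkenes should survive the short, cold, weakly acidic oxidation.

Compound list
1 | 2,4,4-trimethylcyclohex-2-en-1-one | CC1=CC(C)(C)CCC1=O | starting material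
2 | (1R)-2,4,4-trimethylcyclohex-2-en-1-ol | O[C@@H]1CCC(C)(C)C=C1C | intermediate
3 | N,N-dimethyl-1-{[(1R)-2,4,4-trimethylcyclohex-2-en-1-yl]oxy}ethen-1-amine (ketene N,O-acetal) | C=C(N(C)C)O[C@@H]1CCC(C)(C)C=C1C | intermediate
4 | N,N-dimethyl-2-[(1S)-2,6,6-trimethylcyclohex-2-en-1-yl]acetamide | CN(C)C(=O)C[C@@H]1C(C)=CCCC1(C)C | intermediate
5 | 2-[(1S)-2,6,6-trimethylcyclohex-2-en-1-yl]ethan-1-ol | OCC[C@@H]1C(C)=CCCC1(C)C | intermediate
6 | (6S)-6-(2-iodoethyl)-1,5,5-trimethylcyclohex-1-ene | ICC[C@@H]1C(C)=CCCC1(C)C | intermediate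
7 | (6S)-6-(but-3-yn-1-yl)-1,5,5-trimethylcyclohex-1-ene | C#CCC[C@@H]1C(C)=CCCC1(C)C | intermediate
8 | (R)-citronellal, (3R)-3,7-dimethyloct-6-enal | O=CC[C@H](C)CCC=C(C)C | starting material
9 | (2R,3R)-2-chloro-3,7-dimethyloct-6-enal | O=C[C@H](Cl)[C@H](C)CCC=C(C)C | intermediate
10 | (2R,3R)-2-chloro-3,7-dimethyloct-6-en-1-ol | OC[C@H](Cl)[C@H](C)CCC=C(C)C | intermediate
11 | (2S)-2-[(2R)-6-methylhept-5-en-2-yl]oxirane | C1O[C@H]1[C@H](C)CCC=C(C)C | intermediate
12 | (4R)-4-[(2S)-oxiran-2-yl]pentanal | C1O[C@H]1[C@H](C)CCC=O | intermediate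
13 | (4R)-4-[(2S)-oxiran-2-yl]pentan-1-ol | C1O[C@H]1[C@H](C)CCCO | intermediate
14 | (2S)-2-[(2R)-5-chloropentan-2-yl]oxirane | C1O[C@H]1[C@H](C)CCCCl | intermediate
15 | dimethyl{(1E)-2-methyl-4-[(1S)-2,6,6-trimethylcyclohex-2-en-1-yl]but-1-en-1-yl}alumane | CC1=CCCC(C)(C)[C@@H]1CC/C(C)=C/[Al](C)C | intermediate
16 | lithium butyl(dimethyl){(1E)-2-methyl-4-[(1S)-2,6,6-trimethylcyclohex-2-en-1-yl]but-1-en-1-yl}aluminate | [Li+].CCCC[Al-](C)(C)/C=C(\C)CC[C@@H]1C(C)=CCCC1(C)C | intermediate
17 | (4R,5R,7E)-1-chloro-4,8-dimethyl-10-[(1S)-2,6,6-trimethylcyclohex-2-en-1-yl]dec-7-en-5-ol | CC1=CCCC(C)(C)[C@@H]1CC/C(C)=C/C[C@@H](O)[C@H](C)CCCCl | intermediate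
18 | (4R,5R,7E)-1-chloro-4,8-dimethyl-10-[(1S)-2,6,6-trimethylcyclohex-2-en-1-yl]dec-7-en-5-yl 2,2-dimethylpropanoate | CC1=CCCC(C)(C)[C@@H]1CC/C(C)=C/C[C@@H](OC(=O)C(C)(C)C)[C@H](C)CCCCl | intermediate
19 | tertiary C10 cation formed from 18 by protonation at C1 | C[C+]1CCCC(C)(C)[C@@H]1CC/C(C)=C/C[C@@H](OC(=O)C(C)(C)C)[C@H](C)CCCCl | intermediate
20 | bicyclic tertiary C8 cation formed by C9–C10 bond formation | C[C+]1CC[C@H]2C(C)(C)CCC[C@]2(C)[C@H]1C[C@@H](OC(=O)C(C)(C)C)[C@H](C)CCCCl | intermediate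
21 | (2R,3R)-6-chloro-3-methyl-1-[(1S,4aS,8aS)-2,5,5,8a-tetramethyl-1,4,4a,5,6,7,8,8a-octahydronaphthalen-1-yl]hexan-2-yl 2,2-dimethylpropanoate | CC1=CC[C@H]2C(C)(C)CCC[C@]2(C)[C@H]1C[C@@H](OC(=O)C(C)(C)C)[C@H](C)CCCCl | intermediate
22 | (2R,3R)-3-methyl-1-[(1S,4aS,8aS)-2,5,5,8a-tetramethyl-1,4,4a,5,6,7,8,8a-octahydronaphthalen-1-yl]oct-7-yn-2-yl 2,2-dimethylpropanoate | CC1=CC[C@H]2C(C)(C)CCC[C@]2(C)[C@H]1C[C@@H](OC(=O)C(C)(C)C)[C@H](C)CCCC#C | intermediate
23 | 2-(chloromethyl)-1,4-dimethoxybenzene (2,5-dimethoxybenzyl chloride) | COc1ccc(OC)c(CCl)c1 | starting material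
24 | dimethyl[(1E,6R,7R)-2,6-dimethyl-7-(pivaloyloxy)-8-[(1S,4aS,8aS)-2,5,5,8a-tetramethyl-1,4,4a,5,6,7,8,8a-octahydronaphthalen-1-yl]oct-1-en-1-yl]alumane | CC1=CC[C@H]2C(C)(C)CCC[C@]2(C)[C@H]1C[C@@H](OC(=O)C(C)(C)C)[C@H](C)CCC/C(C)=C/[Al](C)C | intermediate
25 | (2R,3R,7E)-9-(2,5-dimethoxyphenyl)-3,7-dimethyl-1-[(1S,4aS,8aS)-2,5,5,8a-tetramethyl-1,4,4a,5,6,7,8,8a-octahydronaphthalen-1-yl]non-7-en-2-yl 2,2-dimethylpropanoate | CC1=CC[C@H]2C(C)(C)CCC[C@]2(C)[C@H]1C[C@@H](OC(=O)C(C)(C)C)[C@H](C)CCC/C(C)=C/Cc1cc(OC)ccc1OC | intermediate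
26 | (2R,3R,7E)-9-(2,5-dimethoxyphenyl)-3,7-dimethyl-1-[(1S,4aS,8aS)-2,5,5,8a-tetramethyl-1,4,4a,5,6,7,8,8a-octahydronaphthalen-1-yl]non-7-en-2-ol | CC1=CC[C@H]2C(C)(C)CCC[C@]2(C)[C@H]1C[C@@H](O)[C@H](C)CCC/C(C)=C/Cc1cc(OC)ccc1OC | intermediate
27 | (2R,3R,7E)-9-(2,5-dimethoxyphenyl)-3,7-dimethyl-1-[(1S,4aS,8aS)-2,5,5,8a-tetramethyl-1,4,4a,5,6,7,8,8a-octahydronaphthalen-1-yl]non-7-en-2-yl hydrogen sulfate | CC1=CC[C@H]2C(C)(C)CCC[C@]2(C)[C@H]1C[C@@H](OS(=O)(=O)O)[C@H](C)CCC/C(C)=C/Cc1cc(OC)ccc1OC | intermediate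
28 | (2R,3R,7E)-9-(3,6-dioxocyclohexa-1,4-dien-1-yl)-3,7-dimethyl-1-[(1S,4aS,8aS)-2,5,5,8a-tetramethyl-1,4,4a,5,6,7,8,8a-octahydronaphthalen-1-yl]non-7-en-2-yl hydrogen sulfate | CC1=CC[C@H]2C(C)(C)CCC[C@]2(C)[C@H]1C[C@@H](OS(=O)(=O)O)[C@H](C)CCC/C(C)=C/CC1=CC(=O)C=CC1=O | intermediate
29 | (2R,3R,7E)-9-(2,5-dihydroxyphenyl)-3,7-dimethyl-1-[(1S,4aS,8aS)-2,5,5,8a-tetramethyl-1,4,4a,5,6,7,8,8a-octahydronaphthalen-1-yl]non-7-en-2-yl hydrogen sulfate | CC1=CC[C@H]2C(C)(C)CCC[C@]2(C)[C@H]1C[C@@H](OS(=O)(=O)O)[C@H](C)CCC/C(C)=C/Cc1cc(O)ccc1O | target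

Total step count: 16.
Longest linear sequence: 13 steps (steps 1 to 5, then 9 to 16, from compound 1); steps 6 to 8 make the oxirane branch that joins at step 9.

Steps most likely to fail

Step 11. The C8 cation may lose a proton toward the exocyclic methyl or toward C9 instead of C7. A 1,2-hydride shift from C5 to C10 before ring closure would also erode the configuration of ring A. The fallback changes the terminating event from proton loss to capture by oxygen. It sets out from alcohol 17: with the C12 hydroxyl free, ClSO3H in i-PrNO2 at −78 °C should close ring B and a tetrahydrofuran in one operation (the ambroxide-type closure) and give the tricyclic ether (2R,3aR,5aS,9aS,9bR)-2-[(2R)-5-chloropentan-2-yl]-3a,6,6,9a-tetramethyldodecahydronaphtho[2,1-b]furan F1, a single saturated compound that can be purified before the alkene is introduced. Acylative cleavage of the tertiary C8–O bond of F1 with pivalic anhydride and catalytic FeCl3 in CH2Cl2 at 0 °C then puts the pivalate on O12 and forms the ring alkene from a contact ion pair in a weakly acidic medium. This opening goes through the same C8 cation, so the position of the double bond is not guaranteed, and any exocyclic isomer would be removed on AgNO3-impregnated silica. The fallback comes back to the route at 21.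

Step 9. The alkenylalanate may open the α-branched oxirane slowly, so that transfer of butyl or methyl and Lewis-acid rearrangement of the oxirane compete. The fallback builds the C8=C9 alkene on the oxirane fragment and joins the halves at C7–C8 by a B-alkyl Suzuki coupling. It sets out from oxirane 14 and iodide 6.
- 14 is opened at its CH2 carbon with 1-propynyllithium and BF3·OEt2 (THF, −78 °C) to the homopropargylic alcohol (5R,6R)-9-chloro-6-methylnon-2-yn-5-ol F2.
- F2 is acylated (pivaloyl chloride, DMAP, pyridine) to (5R,6R)-9-chloro-6-methylnon-2-yn-5-yl 2,2-dimethylpropanoate F3.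
- Hydrozirconation of F3 with Cp2Zr(H)Cl (zirconium on the methyl-bearing carbon after equilibration) and iodination gives the vinyl iodide (2E,5R,6R)-9-chloro-2-iodo-6-methylnon-2-en-5-yl 2,2-dimethylpropanoate F4.
- Iodide 6 is converted in one flask (t-BuLi, then B-methoxy-9-BBN, THF, −78 °C) into lithium methoxy{2-[(1S)-2,6,6-trimethylcyclohex-2-en-1-yl]ethyl}-9-borabicyclo[3.3.1]nonan-9-uide F5.
- F5 is cross-coupled with F4 (PdCl2(dppf), K3PO4, DMF, 25 °C), which comes back to the route at 18.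

Step 16. The cerium reagent may oxidize the two electron-rich trisubstituted alkenes, and the amphiphilic sulfate may be lost in the aqueous cerium work-up. The fallback changes the order of events so that the oxidation is done on a neutral lipid before the sulfate is in place. It sets out from alcohol 26: (NH4)2Ce(NO3)6 in MeCN/H2O at 0 °C gives the quinone alcohol (2R,3R,7E)-9-(3,6-dioxocyclohexa-1,4-dien-1-yl)-3,7-dimethyl-1-[(1S,4aS,8aS)-2,5,5,8a-tetramethyl-1,4,4a,5,6,7,8,8a-octahydronaphthalen-1-yl]non-7-en-2-ol F6, which is extracted and chromatographed. Sulfation of its only hydroxyl with SO3·pyridine in DMF at 0 °C gives the quinone sulfate, where the fallback comes back to the route at 28. Reduction with Na2S2O4 as in step 16 then gives 29.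

Further compounds
F1 | step 11 | (2R,3aR,5aS,9aS,9bR)-2-[(2R)-5-chloropentan-2-yl]-3a,6,6,9a-tetramethyldodecahydronaphtho[2,1-b]furan | C[C@@]12CC[C@H]3C(C)(C)CCC[C@]3(C)[C@H]1C[C@@H](O2)[C@H](C)CCCCl
F2 | step 9 | (5R,6R)-9-chloro-6-methylnon-2-yn-5-ol | CC#CC[C@@H](O)[C@H](C)CCCCl
F3 | step 9 | (5R,6R)-9-chloro-6-methylnon-2-yn-5-yl 2,2-dimethylpropanoate | CC#CC[C@@H](OC(=O)C(C)(C)C)[C@H](C)CCCCl
F4 | step 9 | (2E,5R,6R)-9-chloro-2-iodo-6-methylnon-2-en-5-yl 2,2-dimethylpropanoate | C/C(I)=C\C[C@@H](OC(=O)C(C)(C)C)[C@H](C)CCCCl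
F5 | step 9 | lithium methoxy{2-[(1S)-2,6,6-trimethylcyclohex-2-en-1-yl]ethyl}-9-borabicyclo[3.3.1]nonan-9-uide | [Li+].CO[B-]1(CC[C@@H]2C(C)=CCCC2(C)C)C3CCCC1CCC3
F6 | step 16 | (2R,3R,7E)-9-(3,6-dioxocyclohexa-1,4-dien-1-yl)-3,7-dimethyl-1-[(1S,4aS,8aS)-2,5,5,8a-tetramethyl-1,4,4a,5,6,7,8,8a-octahydronaphthalen-1-yl]non-7-en-2-ol | CC1=CC[C@H]2C(C)(C)CCC[C@]2(C)[C@H]1C[C@@H](O)[C@H](C)CCC/C(C)=C/CC1=CC(=O)C=CC1=O
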